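Numbering (trinervitane): C19H2=C8, C9H2, C10H2, C11(OH), C12(CH3), C13H2, C14(OH), C1=C15(CH3), C16(H), C7(H), C6H2, C5H2, C4(CH3), C3(OAc), C2(OAc). Rings: cyclopentane C4–C5–C6–C7–C16, cyclohexene C1–C2–C3–C4–C16–C15, eleven-membered ring C7–C8–C9–C10–C11–C12–C13–C14–C1–C15–C16.
Enabling feature: on the cyclopentane the three outward bonds C4–C3, C16–C15 and C7–C8 are all cis, and C3 and C8 both end as functionalised carbons. Joining C3 to C8 by a double bond turns the ring into a bicyclo[2.2.1]heptene (C16 = one-carbon bridge, C5–C6 = two-carbon bridge), the Diels–Alder adduct of a 1,3-dimethylfulvene and an ethylene equivalent.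
Key disconnection: an enantioselective Diels–Alder reaction of the flat 6-acetoxyfulvene 6 with an acrylimide forms C4–C5 and C6–C7 and fixes C4 and C7. The carboxyl activator is excised in step 7, and ring-rearrangement metathesis (step 6) cuts C3=C8 again, so that C3 closes the cyclohexene onto an allyl group on C15 and C8 leaves as an isopropenyl group.
Further disconnections: C1–C14 (intramolecular Nozaki–Hiyama–Kishi reaction of a C1 vinyl iodide with the C14 aldehyde), C9–C10 (allyllithium from the isopropenyl group plus epoxide 23, which brings C11 and C12), and the C2/C3 oxygens and C1=C15 from a diene / singlet-oxygen / Babler–Dauben sequence.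
Ring order: cyclopentane (as norbornene, step 3), cyclohexene (step 6), eleven-membered ring (step 24). Absolute configuration comes from the copper–bis(oxazoline) catalyst (core) and an iridium-catalysed crotylation (C11, C12).

Key step: step 3

Remark: where a chiral ligand or reagent is named, the antipode meant is the one that gives the configuration drawn in the product SMILES. The enol acetate geometry in 6 and 8 and the carbinol centre C15 in 11–13 and 24–26 are mixtures that are erased later and are left open in the SMILES.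

Step 1
Reactants: 1 3-methylcyclopent-2-en-1-one
Product: 3 1,3-dimethylcyclopenta-1,3-diene, via 1,3-dimethylcyclopent-2-en-1-ol 2 (not isolated)
Conditions: MeLi, Et2O, −78 to 0 °C; then TsOH (cat.), H2O, pentane, 0 °C; distil
Reagents that add atoms: methyllithium, C[Li]
Why: 1,2-addition of the organolithium to the enone and acid-catalysed dehydration of the tertiary allylic alcohol give the diene (double-bond isomers give the same anion in step 2); no stereocentre is formed.

Step 2
Reactants: 3 1,3-dimethylcyclopenta-1,3-diene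
Product: 6 1-(2,4-dimethylcyclopenta-2,4-dien-1-ylidene)ethyl acetate, via sodium 1,3-dimethylcyclopentadienide 4 (not isolated), via sodium 1-(2,4-dimethylcyclopenta-2,4-dien-1-ylidene)ethanolate 5 (not isolated)
Conditions: NaH, THF, 0 °C to rt; EtOAc, reflux; then Ac2O, 0 °C
Reagents that add atoms: ethyl acetate, CCOC(C)=O; acetic anhydride, CC(=O)OC(C)=O
Why: Claisen-type C-acylation of the aromatic cyclopentadienide at a ring CH next to only one methyl (the two such positions are equivalent, the one between the methyls is shielded) and O-acetylation of the 6-oxidofulvene should give the acyloxyfulvene; no stereocentre.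

Step 3
Reactants: 6 1-(2,4-dimethylcyclopenta-2,4-dien-1-ylidene)ethyl acetate; 7 3-acryloyl-1,3-oxazolidin-2-one
Product: 8 3-{[(1S,2S,4S)-7-(1-acetoxyethylidene)-1,5-dimethylbicyclo[2.2.1]hept-5-en-2-yl]carbonyl}-1,3-oxazolidin-2-one (2-endo)
Conditions: [Cu((S,S)-t-Bu-box)](SbF6)2 (10 mol %; box = 2,2'-(propane-2,2-diyl)bis(4-tert-butyl-4,5-dihydrooxazole)), 6 in excess, CH2Cl2, −40 to 0 °C
Reagents that add atoms: none
Why: Proposed new method: the acrylimide, held s-cis by two-point chelation to square-planar divalent copper, adds across the ring diene C4=C3–C8=C7 of the electron-rich acyloxyfulvene in a concerted, asynchronous normal-demand [4+2] cycloaddition; the closest known reactions are the copper–bis(oxazoline)-catalysed acrylimide Diels–Alder reaction of cyclopentadiene and the thermal Diels–Alder reactions of 6-acyloxyfulvenes with acrylic dienophiles. The two new bonds C4–C5 and C6–C7 form suprafacially on one face of the flat five-membered ring and close the cyclopentane C4–C5–C6–C7–C16 as part of a bicyclo[2.2.1]heptene. C4 (quaternary) and C7 are set together by the fulvene face that meets the unshielded face of the bound dienophile (tert-butyl groups of the ligand) in the endo orientation, while C5 only reflects the endo rule and is erased in step 7. Enantiofacial, endo and regio control are needed at once, because the skeleton enantiomer follows from their combination: the C4 methyl (ortho effect) and the C8 methyl (para effect) both send the acyl-bearing carbon to C4, and the chelated imide should be strongly endo-selective. The exocyclic enol acetate keeps the diene from the 1,5-hydrogen shifts of 5-substituted cyclopentadienes and makes C16 a ketone α-carbon, whose configuration is set in step 4.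

Step 4
Reactants: 8 Diels–Alder adduct
Product: 10 7-syn-acetyl-1,5-dimethylbicyclo[2.2.1]hept-5-ene-2-endo-carboxylic acid, via peroxy acid 9 (not isolated)
Conditions: LiOH, H2O2, THF/H2O, 0 °C to rt; Na2SO3; then H3O+
Reagents that add atoms: hydrogen peroxide, OO
Why: hydroperoxide cleaves the exocyclic imide carbonyl (standard acyl-oxazolidinone hydrolysis) and the enol acetate, and the freed ketone should equilibrate at C16 under the basic conditions to the epimer with the acetyl group over the C3=C8 double bond, away from the exo hydrogens on C5 and C6, which is the C16 configuration of the target.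

Step 5
Reactants: 10 keto acid
Product: 11 7-syn-(2-hydroxypent-4-en-2-yl)-1,5-dimethylbicyclo[2.2.1]hept-5-ene-2-endo-carboxylic acid
Conditions: allylMgBr (3 equiv), THF, −78 °C; aq. NH4Cl
Reagents that add atoms: allylmagnesium bromide, C=CC[Mg]Br
Why: Grignard 1,2-addition to the methyl ketone (the carboxylate is inert) puts C1 and C2 on C15; the new carbinol centre is of no account because C15 becomes sp2 in step 15.

Step 6
Reactants: 11 allyl carbinol
Product: 12 cis-fused 7-hydroxy-3a,7-dimethyl-1-(prop-1-en-2-yl)-2,3,3a,6,7,7a-hexahydro-1H-indene-3-carboxylic acid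
Conditions: second-generation Hoveyda–Grubbs catalyst RuCl2(H2IMes)(=CH-C6H4-2-O-i-Pr) (5 mol %), ethylene (1 atm), toluene, 50 °C
Reagents that add atoms: none
Why: ring-rearrangement metathesis (ring opening/ring closing, a net isomerisation) driven by norbornene strain: the alkylidene on C2 should bond to the unsubstituted alkene carbon C3 on the exo face and close the cyclohexene (C2=C3), the methylated carbon C8 leaves as an isopropenyl group, and the cis ring fusion and the cis C7 side chain are inherited from the bicycle.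

Step 7
Reactants: 12 hydrindene acid
Product: 13 cis-fused 3a,7-dimethyl-1-(prop-1-en-2-yl)-2,3,3a,6,7,7a-hexahydro-1H-inden-7-ol
Conditions: 9-mesityl-10-methylacridinium tetrafluoroborate (5 mol %), PhSSPh (10 mol %), i-Pr2NEt (20 mol %), CF3CH2OH, blue LEDs, rt
Reagents that add atoms: none
Why: photoredox hydrodecarboxylation (oxidation of the carboxylate, loss of CO2, hydrogen-atom transfer from thiophenol to the C5 radical) removes the activating carboxyl; it is run after ring opening because a norbornenyl radical would rearrange, and without electrophilic acid activation, which could lactonise onto the C15 hydroxyl.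

Step 8
Reactants: 14 2-(benzyloxy)ethan-1-ol; 15 but-3-en-2-yl acetate
Product: 17 (2R,3R)-1-(benzyloxy)-3-methylpent-4-en-2-ol, via 2-(benzyloxy)acetaldehyde 16 (not isolated)
Conditions: [Ir(cod)Cl]2 (2.5 mol %), (R)-SEGPHOS (5 mol %), 4-cyano-3-nitrobenzoic acid (10 mol %), Cs2CO3 (20 mol %), THF, 90 °C
Reagents that add atoms: none
Why: iridium-catalysed transfer-hydrogenative carbonyl crotylation: the alcohol is dehydrogenated to the aldehyde, which is attacked by the (E)-crotyliridium species through a closed chair transition state, so the anti relation of C11–OH and C12–CH3 follows from the geometry and the absolute sense from the ligand.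

Step 9
Reactants: 17 homoallylic alcohol
Product: 19 (3R,4R)-5-(benzyloxy)-3-methylpentane-1,4-diol, via bis(9-BBN) adduct 18 (not isolated)
Conditions: 9-BBN (2.5 equiv), THF, 0 °C to rt; then NaOH, H2O2, 0 °C
Reagents that add atoms: hydrogen peroxide, OO
Why: anti-Markovnikov hydroboration–oxidation of the terminal alkene gives the primary alcohol that becomes C14; the stereocentres are not touched.

Step 10
Reactants: 19 diol
Product: 20 (2R,3R)-1-(benzyloxy)-5-[(tert-butyldimethylsilyl)oxy]-3-methylpentan-2-ol
Conditions: TBSCl, imidazole, CH2Cl2, −20 °C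
Reagents that add atoms: tert-butyl(chloro)dimethylsilane, CC(C)(C)[Si](C)(C)Cl
Why: the primary hydroxyl is silylated much faster than the secondary one (selective silyl ether formation).

Step 11
Reactants: 20 benzyl ether
Product: 21 (2R,3R)-5-[(tert-butyldimethylsilyl)oxy]-3-methylpentane-1,2-diol
Conditions: H2 (1 atm), Pd/C, EtOAc, rt
Reagents that add atoms: none
Why: hydrogenolysis of the benzyl ether; the silyl ether is stable.

Step 12
Reactants: 21 1,2-diol
Product: 23 (2R)-2-{(2R)-4-[(tert-butyldimethylsilyl)oxy]butan-2-yl}oxirane, via primary tosylate 22 (not isolated)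
Conditions: NaH, 1-tosylimidazole, THF, 0 °C to rt
Reagents that add atoms: none
Why: selective sulfonylation of the primary hydroxyl and intramolecular Williamson closure by the secondary alkoxide; C11 keeps its configuration because the displacement takes place at C10.

Step 13
Reactants: 13 hydrindenol; 23 epoxide
Product: 25 hydrindenol with the C7 side chain C8(=CH2)–CH2–CH2–CH(OH)–CH(CH3)–CH2–CH2–OTBS (11S,12R), via dilithio alkoxide 24 (not isolated)
Conditions: n-BuLi (2.2 equiv), TMEDA, hexane, 0 °C to rt; then 23, THF, −78 to 0 °C; H2O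
Reagents that add atoms: none
Why: after deprotonation of the hydroxyl, n-BuLi·TMEDA should metalate the methyl of the isopropenyl group (allylic lithiation, as known for the isopropenyl group of limonene), and the symmetrical 2-substituted allyllithium opens the epoxide at its CH2 end (SN2), which forms C9–C10, keeps the C8=C19 methylene and brings C11 and C12 in unchanged.

Step 14
Reactants: 25 diol
Product: 26 11-O-triisopropylsilyl ether of 25
Conditions: TIPSOTf, 2,6-lutidine, CH2Cl2, −78 °C
Reagents that add atoms: triisopropylsilyl trifluoromethanesulfonate, CC(C)[Si](OS(=O)(=O)C(F)(F)F)(C(C)C)C(C)C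
Why: silylation of the secondary hydroxyl; the tertiary hydroxyl is too hindered to react at this temperature.

Step 15
Reactants: 26 tertiary alcohol
Product: 27 diene C15=C1–C2=C3
Conditions: Burgess reagent (methyl N-(triethylammoniosulfonyl)carbamate), benzene, 50 °C
Reagents that add atoms: none
Why: syn elimination of the tertiary sulfamate toward the allylic C1–H should give the conjugated cyclohexadiene (most acidic β-hydrogen, conjugated product); the C15 centre disappears.

Step 16
Reactants: 27 diene
Product: 29 3,15-diol with C1=C2 (C3–OH cis to the C4 methyl), via endoperoxide 28 (not isolated)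
Conditions: O2, tetraphenylporphyrin (cat.), hν, CH2Cl2, −20 °C; then thiourea, MeOH, rt
Reagents that add atoms: dioxygen, O=O
Why: [4+2] cycloaddition of singlet oxygen to the cyclohexadiene from the face opposite the fused cyclopentane and its C7 side chain (the face of C4–CH3 and C16–H), followed by reduction of the O–O bond, should place the C3 oxygen cis to the C4 methyl as in the target.

Step 17
Reactants: 29 ene-diol
Product: 30 3-acetate of 29
Conditions: Ac2O, pyridine, DMAP (cat.), CH2Cl2, 0 °C
Reagents that add atoms: acetic anhydride, CC(=O)OC(C)=O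
Why: acetylation of the secondary allylic hydroxyl; the tertiary hydroxyl does not react under these conditions.

Step 18
Reactants: 30 tertiary allylic alcohol
Product: 31 enone (C2=O, C1=C15, 3-acetoxy)
Conditions: pyridinium chlorochromate [C5H5NH][CrO3Cl], NaOAc, 4 Å molecular sieves, CH2Cl2, rt
Reagents that add atoms: none
Why: Babler–Dauben oxidative transposition: the chromate ester of the tertiary allylic alcohol undergoes a [3,3] shift to C2 and is oxidised, which gives the ketone at C2 and the C1=C15 double bond.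

Step 19
Reactants: 31 enone
Product: 32 1-iodo enone
Conditions: I2, pyridine, CH2Cl2, 0 °C to rt
Reagents that add atoms: iodine, [I][I]
Why: α-iodination of the enone by conjugate addition of pyridine, iodination of the enolate and elimination, as for 3-methylcyclohex-2-enone.

Step 20
Reactants: 32 iodo enone
Product: 33 allylic alcohol (2-OH trans to 3-OAc)
Conditions: NaBH4, CeCl3·7H2O, MeOH, −78 °C
Reagents that add atoms: none
Why: Luche 1,2-reduction; hydride is expected to arrive on the face that carries the C3 acetoxy group and the C4 methyl, because the other face is covered by the fused cyclopentane, which gives the C2 alcohol trans to the C3 acetate.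

Step 21
Reactants: 33 allylic alcohol
Product: 34 2,3-diacetate
Conditions: Ac2O, pyridine, DMAP (cat.), CH2Cl2, rt
Reagents that add atoms: acetic anhydride, CC(=O)OC(C)=O
Why: DMAP-catalysed acetylation of the remaining secondary hydroxyl (an acetyl shift between O2 and O3 would be of no account).

Step 22
Reactants: 34 bis-silyl ether
Product: 35 primary alcohol at C14
Conditions: HF·pyridine, pyridine, THF, 0 °C
Reagents that add atoms: none
Why: the primary tert-butyldimethylsilyl ether is cleaved much faster than the secondary triisopropylsilyl ether, and the acetates are stable.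

Step 23
Reactants: 35 primary alcohol
Product: 36 C14 aldehyde
Conditions: Dess–Martin periodinane, NaHCO3, CH2Cl2, rt
Reagents that add atoms: none
Why: mild oxidation of the primary alcohol that leaves the vinyl iodide, the acetates and the silyl ether untouched.

Step 24
Reactants: 36 iodo aldehyde
Product: 37 11-O-triisopropylsilyl ether of the target
Conditions: CrCl2 (10 equiv), NiCl2 (cat.), DMSO/THF, rt, high dilution
Reagents that add atoms: none
Why: intramolecular Nozaki–Hiyama–Kishi reaction: nickel-catalysed formation of the C1 vinylchromium species and its addition to the C14 aldehyde close the eleven-membered ring (as in closures onto 2-iodo-3-methylcyclohexenyl units); the C14 configuration is under control of the macrocyclic transition state and should favour the face that keeps the chain away from the C2 acetate.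

Step 25
Reactants: 37 silyl ether
Product: 38 target
Conditions: HF·pyridine, THF, rt
Reagents that add atoms: none
Why: fluoride-mediated cleavage of the secondary silyl ether under conditions that do not move or cleave the acetates.

Compound list
1 | 3-methylcyclopent-2-en-1-one | CC1=CC(=O)CC1 | starting material
2 | 1,3-dimethylcyclopent-2-en-1-ol | CC1=CC(C)(O)CC1 | intermediate
3 | 1,3-dimethylcyclopenta-1,3-diene | CC1=CC(C)=CC1 | intermediate
4 | sodium 1,3-dimethylcyclopentadienide | [Na+].CC1=CC(C)=C[CH-]1 | intermediate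
5 | sodium 1-(2,4-dimethylcyclopenta-2,4-dien-1-ylidene)ethan-1-olate | [Na+].CC([O-])=C1C(C)=CC(C)=C1 | intermediate
6 | 1-(2,4-dimethylcyclopenta-2,4-dien-1-ylidene)ethyl acetate (6-acetoxy-1,3,6-trimethylfulvene, E/Z mixture) | CC(OC(C)=O)=C1C(C)=CC(C)=C1 | intermediate
7 | 3-acryloyl-1,3-oxazolidin-2-one | C=CC(=O)N1CCOC1=O | starting material
8 | 3-{[(1S,2S,4S)-7-(1-acetoxyethylidene)-1,5-dimethylbicyclo[2.2.1]hept-5-en-2-yl]carbonyl}-1,3-oxazolidin-2-one (2-endo) | C[C@@]12[C@@H](C(=O)N3CCOC3=O)C[C@@H](C(C)=C1)C2=C(C)OC(C)=O | intermediate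
9 | 7-syn-acetyl-1,5-dimethylbicyclo[2.2.1]hept-5-ene-2-endo-peroxycarboxylic acid | C[C@@]12[C@@H](C(=O)OO)C[C@@H](C(C)=C1)[C@H]2C(C)=O | intermediate
10 | 7-syn-acetyl-1,5-dimethylbicyclo[2.2.1]hept-5-ene-2-endo-carboxylic acid (acetyl on the side of the ring double bond) | C[C@@]12[C@@H](C(=O)O)C[C@@H](C(C)=C1)[C@H]2C(C)=O | intermediate
11 | 7-syn-(2-hydroxypent-4-en-2-yl)-1,5-dimethylbicyclo[2.2.1]hept-5-ene-2-endo-carboxylic acid (carbinol epimers) | C[C@@]12[C@@H](C(=O)O)C[C@@H](C(C)=C1)[C@H]2C(C)(O)CC=C | intermediate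
12 | cis-fused 7-hydroxy-3a,7-dimethyl-1-(prop-1-en-2-yl)-2,3,3a,6,7,7a-hexahydro-1H-indene-3-carboxylic acid (isopropenyl cis to C7, carboxyl trans to the 3a-methyl, C7 epimers) | C=C(C)[C@@H]1C[C@H](C(=O)O)[C@]2(C)C=CCC(C)(O)[C@H]12 | intermediate
13 | cis-fused 3a,7-dimethyl-1-(prop-1-en-2-yl)-2,3,3a,6,7,7a-hexahydro-1H-inden-7-ol (isopropenyl cis to C7, C7 epimers) | C=C(C)[C@@H]1CC[C@]2(C)C=CCC(C)(O)[C@H]12 | intermediate
14 | 2-(benzyloxy)ethan-1-ol | OCCOCc1ccccc1 | starting material
15 | but-3-en-2-yl acetate (racemic) | CC(OC(C)=O)C=C | starting material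
16 | 2-(benzyloxy)acetaldehyde | O=CCOCc1ccccc1 | intermediate
17 | (2R,3R)-1-(benzyloxy)-3-methylpent-4-en-2-ol | C=C[C@@H](C)[C@@H](O)COCc1ccccc1 | intermediate
18 | bis(9-borabicyclo[3.3.1]nonan-9-yl) adduct of 17 (boron on the terminal carbon and on the oxygen) | B1(C2CCCC1CCC2)CC[C@@H](C)[C@@H](OB1C2CCCC1CCC2)COCc1ccccc1 | intermediate
19 | (3R,4R)-5-(benzyloxy)-3-methylpentane-1,4-diol | OCC[C@@H](C)[C@@H](O)COCc1ccccc1 | intermediate
20 | (2R,3R)-1-(benzyloxy)-5-[(tert-butyldimethylsilyl)oxy]-3-methylpentan-2-ol | CC(C)(C)[Si](C)(C)OCC[C@@H](C)[C@@H](O)COCc1ccccc1 | intermediate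
21 | (2R,3R)-5-[(tert-butyldimethylsilyl)oxy]-3-methylpentane-1,2-diol | CC(C)(C)[Si](C)(C)OCC[C@@H](C)[C@@H](O)CO | intermediate
22 | (2R,3R)-5-[(tert-butyldimethylsilyl)oxy]-2-hydroxy-3-methylpentyl 4-methylbenzenesulfonate | CC(C)(C)[Si](C)(C)OCC[C@@H](C)[C@@H](O)COS(=O)(=O)c1ccc(C)cc1 | intermediate
23 | (2R)-2-{(2R)-4-[(tert-butyldimethylsilyl)oxy]butan-2-yl}oxirane | C1O[C@@H]1[C@H](C)CCO[Si](C)(C)C(C)(C)C | intermediate
24 | dilithio derivative of 13 (lithium alkoxide, CH2Li in place of the isopropenyl CH3) | [Li]CC(=C)[C@@H]1CC[C@]2(C)C=CCC(C)(O[Li])[C@H]12 | intermediate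
25 | 13 with the C7 side chain C8(=CH2)–CH2–CH2–CH(OH)–CH(CH3)–CH2–CH2–OTBS, (11S,12R) | C=C(CC[C@H](O)[C@H](C)CCO[Si](C)(C)C(C)(C)C)[C@@H]1CC[C@]2(C)C=CCC(C)(O)[C@H]12 | intermediate
26 | 11-O-triisopropylsilyl ether of 25 | C=C(CC[C@H](O[Si](C(C)C)(C(C)C)C(C)C)[C@H](C)CCO[Si](C)(C)C(C)(C)C)[C@@H]1CC[C@]2(C)C=CCC(C)(O)[C@H]12 | intermediate
27 | diene from 26 (C15=C1–C2=C3) | C=C(CC[C@H](O[Si](C(C)C)(C(C)C)C(C)C)[C@H](C)CCO[Si](C)(C)C(C)(C)C)[C@@H]1CC[C@]2(C)C=CC=C(C)[C@H]12 | intermediate
28 | 3,15-epidioxide of 27 (peroxide bridge on the face of the C4 methyl) | C=C(CC[C@H](O[Si](C(C)C)(C(C)C)C(C)C)[C@H](C)CCO[Si](C)(C)C(C)(C)C)[C@@H]1CC[C@]2(C)[C@@H]3C=C[C@@](C)(OO3)[C@H]12 | intermediate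
29 | 3,15-diol with C1=C2 (both hydroxyls on the face of the C4 methyl) | C=C(CC[C@H](O[Si](C(C)C)(C(C)C)C(C)C)[C@H](C)CCO[Si](C)(C)C(C)(C)C)[C@@H]1CC[C@]2(C)[C@@H](O)C=C[C@@](C)(O)[C@H]12 | intermediate
30 | 3-acetate of 29 | C=C(CC[C@H](O[Si](C(C)C)(C(C)C)C(C)C)[C@H](C)CCO[Si](C)(C)C(C)(C)C)[C@@H]1CC[C@]2(C)[C@@H](OC(C)=O)C=C[C@@](C)(O)[C@H]12 | intermediate
31 | enone: C2=O, C1=C15, 3-acetoxy (cis to the C4 methyl) | C=C(CC[C@H](O[Si](C(C)C)(C(C)C)C(C)C)[C@H](C)CCO[Si](C)(C)C(C)(C)C)[C@@H]1CC[C@]2(C)[C@@H](OC(C)=O)C(=O)C=C(C)[C@H]12 | intermediate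
32 | 1-iodo derivative of 31 | C=C(CC[C@H](O[Si](C(C)C)(C(C)C)C(C)C)[C@H](C)CCO[Si](C)(C)C(C)(C)C)[C@@H]1CC[C@]2(C)[C@@H](OC(C)=O)C(=O)C(I)=C(C)[C@H]12 | intermediate
33 | allylic alcohol from 32 (2-OH trans to 3-OAc) | C=C(CC[C@H](O[Si](C(C)C)(C(C)C)C(C)C)[C@H](C)CCO[Si](C)(C)C(C)(C)C)[C@@H]1CC[C@]2(C)[C@@H](OC(C)=O)[C@H](O)C(I)=C(C)[C@H]12 | intermediate
34 | 2,3-diacetate of 33 | C=C(CC[C@H](O[Si](C(C)C)(C(C)C)C(C)C)[C@H](C)CCO[Si](C)(C)C(C)(C)C)[C@@H]1CC[C@]2(C)[C@@H](OC(C)=O)[C@H](OC(C)=O)C(I)=C(C)[C@H]12 | intermediate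
35 | primary C14 alcohol from 34 | C=C(CC[C@H](O[Si](C(C)C)(C(C)C)C(C)C)[C@H](C)CCO)[C@@H]1CC[C@]2(C)[C@@H](OC(C)=O)[C@H](OC(C)=O)C(I)=C(C)[C@H]12 | intermediate
36 | C14 aldehyde from 35 | C=C(CC[C@H](O[Si](C(C)C)(C(C)C)C(C)C)[C@H](C)CC=O)[C@@H]1CC[C@]2(C)[C@@H](OC(C)=O)[C@H](OC(C)=O)C(I)=C(C)[C@H]12 | intermediate
37 | 11-O-triisopropylsilyl ether of the target | C=C1CC[C@H](O[Si](C(C)C)(C(C)C)C(C)C)[C@H](C)C[C@H](O)C2=C(C)[C@@H]3[C@H]1CC[C@]3(C)[C@@H](OC(C)=O)[C@@H]2OC(C)=O | intermediate
38 | CNP0114864.2 (2,3-diacetoxytrinervita-1(15),8(19)-diene-11,14-diol) | C=C1CC[C@H](O)[C@H](C)C[C@H](O)C2=C(C)[C@@H]3[C@H]1CC[C@]3(C)[C@@H](OC(C)=O)[C@@H]2OC(C)=O | target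

Total step count: 25. Longest linear sequence: 20 steps (steps 1–7 and 13–25, from 1 to 38); the five-step epoxide branch (steps 8–12) joins at step 13.

Steps most likely to fail

Step 3 (the step that carries the label). The fulvene may oligomerise under the copper Lewis acid, react too slowly, or give poor enantiofacial, endo or regio control, which would lower the optical purity of the whole core. Fallback with known chemistry: from 6, a thermal Diels–Alder reaction with phenyl vinyl sulfone (toluene, 90 °C), a standard ethylene equivalent, gives the racemic sulfone adduct F1 (regio- and endo/exo isomers converge later). K2CO3 in MeOH cleaves the enol acetate to the 7-syn-acetyl sulfone F2, allylMgBr gives the carbinol F3, and metathesis as in step 6 gives the hydrindene sulfone F4. Sodium amalgam (Na/Hg, Na2HPO4, MeOH) removes the sulfonyl group to give the racemic hydrindenol F5, which is resolved by preparative chromatography on a chiral stationary phase; the route is rejoined at 13.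

Step 13. Metalation may occur at the ring allylic position C1 or be misdirected by the lithium alkoxide, and the allyllithium may open the epoxide only sluggishly. Fallback: from 13, ene-type allylic chlorination of the isopropenyl group (Ca(OCl)2, CO2, CH2Cl2/H2O) gives the allylic chloride F6, and PhSO2Na in DMF gives the allylic sulfone F7. Its dianion (n-BuLi, THF/HMPA, −78 °C) opens epoxide 23 to the hydroxy sulfone F8, and reductive desulfonylation (sodium amalgam, Na2HPO4, MeOH, −20 °C) returns to 25.

Step 24. Ring closure may be slow relative to reduction of the vinyl iodide, and the facial selectivity at C14 in the eleven-membered transition state may be poor or reversed. Fallback: from 36, if the closure gives mainly the C14 epimer F9, the epimer mixture is oxidised with Dess–Martin periodinane to the C14 ketone F10, which is reduced under reagent control ((R)-2-methyl-CBS-oxazaborolidine, BH3·SMe2, −40 °C) to 37.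

Further compounds
F1 | step 3 | racemic 7-(1-acetoxyethylidene)-1,5-dimethyl-2-(phenylsulfonyl)bicyclo[2.2.1]hept-5-ene (one regio- and stereoisomer drawn) | C[C@@]12[C@@H](S(=O)(=O)c3ccccc3)C[C@@H](C(C)=C1)C2=C(C)OC(C)=O
F2 | step 3 | racemic 7-syn-acetyl-1,5-dimethyl-2-(phenylsulfonyl)bicyclo[2.2.1]hept-5-ene | C[C@@]12[C@@H](S(=O)(=O)c3ccccc3)C[C@@H](C(C)=C1)[C@H]2C(C)=O
F3 | step 3 | racemic 2-[1,5-dimethyl-2-(phenylsulfonyl)bicyclo[2.2.1]hept-5-en-7-syn-yl]pent-4-en-2-ol | C[C@@]12[C@@H](S(=O)(=O)c3ccccc3)C[C@@H](C(C)=C1)[C@H]2C(C)(O)CC=C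
F4 | step 3 | racemic 3-(phenylsulfonyl) derivative of 13 | C=C(C)[C@@H]1C[C@H](S(=O)(=O)c3ccccc3)[C@]2(C)C=CCC(C)(O)[C@H]12
F5 | step 3 | racemate of 13 (relative configuration drawn) | C=C(C)[C@@H]1CC[C@]2(C)C=CCC(C)(O)[C@H]12
F6 | step 13 | 13 with CH2Cl in place of the isopropenyl CH3 | ClCC(=C)[C@@H]1CC[C@]2(C)C=CCC(C)(O)[C@H]12
F7 | step 13 | 13 with CH2SO2Ph in place of the isopropenyl CH3 | C=C(CS(=O)(=O)c1ccccc1)[C@@H]1CC[C@]2(C)C=CCC(C)(O)[C@H]12
F8 | step 13 | 9-(phenylsulfonyl) derivative of 25 (C9 epimers) | C=C(C(C[C@H](O)[C@H](C)CCO[Si](C)(C)C(C)(C)C)S(=O)(=O)c1ccccc1)[C@@H]1CC[C@]2(C)C=CCC(C)(O)[C@H]12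
F9 | step 24 | C14 epimer of 37 | C=C1CC[C@H](O[Si](C(C)C)(C(C)C)C(C)C)[C@H](C)C[C@@H](O)C2=C(C)[C@@H]3[C@H]1CC[C@]3(C)[C@@H](OC(C)=O)[C@@H]2OC(C)=O
F10 | step 24 | C14 ketone of 37 | C=C1CC[C@H](O[Si](C(C)C)(C(C)C)C(C)C)[C@H](C)CC(=O)C2=C(C)[C@@H]3[C@H]1CC[C@]3(C)[C@@H](OC(C)=O)[C@@H]2OC(C)=O
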